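Slowing is what the earlier runs show: each falls fast, then creeps. First order, the zero of this scale, leaves equal percentages at equal times with equal enzyme, but at 3.00 min Saturday's run has 31% left, less than Tuesday's 68%.

common to all: enzyme 1.7 µM
- Tuesday's: substrate 8.5 mM; run made earlier
- Saturday's: substrate 34 mM; run made earlier
- flask: substrate 17 mM; time 15 min

- Tuesday's (time / min: target / %, substrate / %): 0.667: 12, 88; 2.00: 27, 70; 3.00: 38, 68; 5.00: 43, 57; 6.00: 47, 52; 10.0: 56, 46
- Saturday's (time / min: target / %, substrate / %): 1.50: 48, 53; 3.00: 69, 31; 5.00: 81, 20; 6.00: 85, 17; 8.00: 82, 12; 10.0: 86, 14

(readings scatter by 2 percentage points)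

- what was read earlier has a scatter of 2 percentage points, one standard deviation
- steps thought possible: substrate + enzyme -> target + enzyme

1. target present at 15 min, in percent of the substrate charged
2. substrate present at 15 min, in percent of the substrate charged

My own reckoning takes the speed at a moment to follow the substrate concentration at that moment, so that a run passing a concentration continues as a run charged with it (the time shift of reaction progress analysis). By logarithmic interpolation, Saturday's run passes 17 mM at 1.66 min and 8.5 mM at 3.98 min. The lead, this flask's first half-life, the time its substrate needs to fall from its charge to Tuesday's charge, is therefore 2.32 min.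

As a check, Saturday's run at 6.00 min, which is 2.02 min after it passed Tuesday's charge, reads 5.78 mM, and Tuesday's run at 2.00 min reads 5.95 mM.

So this flask at 15 min should stand where Tuesday's run stands at 12.7 min. Tuesday's substrate, averaged with the complement of its target, goes from 52.5% at 6.00 min to 45.0% at 10.0 min. A straight line continues this to 40.0% of Tuesday's charge, which is 20.0% of this flask's charge, leaving 80.0% target.

The forecast differs, with 75% target (67% to 82%) and 25% substrate (18% to 33%); of the stall it says “It looks like the enzyme dying”, or product inhibition.

The flask gives 80.9% target and 19.1% substrate.

    substrate + enzyme → target + enzyme, rate k1*[substrate]^3*[enzyme]/(1 + ([substrate]/Kh1)^3) (16.0 mM, k = 3.20 × 10⁷ M⁻³ s⁻¹)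

The enzyme in the flask stands at 100% of its charge at 15.0 min, and the half-life of the flask's slowest mode as it stands at that time is 6.81 min, 2.94 times the lead of 2.32 min. The flask read at 4.0 min should stand where Tuesday's run stands at 1.68 min; interpolating between Tuesday's first two readings gives 37.7% of this flask's charge, and the flask read then holds 37.7% substrate.

The readings were generated by integration with made-up constants.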